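## Retrosynthetic overview
- The target is cut at the CH2O–C(=O) ester. Both halves come from one hydroxy γ-lactone: fragment A is its ring-opened form and fragment B is its dehydration product, the butenolide acid.
- The hydroxy lactone is made in one radical cascade. An oxalate-derived alkoxycarbonyl radical closes onto C5 (5-exo). The resulting C6 radical is then alkenylated by a β-bromoacrylate, which forms the C5–C(=O) and C6–C7 bonds and sets C5, C6 and the E-alkene.
- The cascade substrate comes from (R)-cryptone by axial hydroxymethylation, which sets C4, followed by mono-oxalate formation.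
- (R)-Cryptone comes from isovaleraldehyde and methyl vinyl ketone by an organocatalytic Michael addition (sets C1) and an aldol condensation.
- Ring order: the cyclohexene forms first, the γ-lactone second by radical closure, and the butenolide of fragment B last by dehydration.

**Assumption:** step 1 gives about 90–95 % ee, and the minor enantiomer is removed after the union in step 10 as separable diastereomers.

**Locants (both six-membered rings):** C1 = CH–iPr; C2 and C3 = CH2; C4 bears the CH2O group; C5 bears the carboxyl carbon; C6 bears the side chain C7H=C8. The target is (1R,4S,5S,6S) in fragment A and (1R,6S) in fragment B, and both alkenes are E.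

## Route

**Step 1**
Reactants: 1 3-methylbutanal (isovaleraldehyde); 2 but-3-en-2-one (methyl vinyl ketone)
Product: 3 (2R)-5-oxo-2-(propan-2-yl)hexanal
Conditions: (R)-2-[methoxy(diphenyl)methyl]pyrrolidine (5 mol %), ethyl 3,4-dihydroxybenzoate (20 mol %), neat, 4 °C
Reagents that add atoms: none
Why: Enamine-catalysed asymmetric Michael addition, in which the E-enamine of 1 is attacked by 2 on the face away from the CPh2(OMe) group of the (R)-catalyst, setting C1 as R.

**Step 2**
Reactants: 3 (2R)-5-oxo-2-(propan-2-yl)hexanal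
Product: 4 (4R)-4-(propan-2-yl)cyclohex-2-en-1-one ((R)-cryptone)
Conditions: LiOH (cat.), i-PrOH, rt
Reagents that add atoms: none
Why: Intramolecular aldol condensation of the methyl ketone onto the aldehyde closes the six-membered ring, and the mild base leaves the γ-stereocentre C1 intact.

**Step 3**
Reactants: 4 (R)-cryptone
Product: 6 (1S,4R)-1-(hydroxymethyl)-4-(propan-2-yl)cyclohex-2-en-1-ol (CH2OH cis to iPr), via silane adduct 5 (not isolated)
Conditions: (i-PrO)Me2SiCH2MgCl, THF, −78 → 0 °C, H2O quench; then 30 % H2O2, KF, KHCO3, MeOH–THF, rt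
Reagents that add atoms: [dimethyl(propan-2-yloxy)silyl]methylmagnesium chloride, CC(C)O[Si](C)(C)C[Mg]Cl; hydrogen peroxide, OO
Why: Tamao nucleophilic hydroxymethylation (1,2-Grignard addition, then Tamao–Fleming oxidation), in which axial attack on the half-chair enone with pseudo-equatorial iPr places the new CH2 cis to iPr and sets C4 as S, the minor epimer being removed by chromatography.

**Step 4**
Reactants: 6 (1S,4R)-1-(hydroxymethyl)-4-(propan-2-yl)cyclohex-2-en-1-ol
Product: 8 caesium 2-{[(1S,4R)-1-hydroxy-4-(propan-2-yl)cyclohex-2-en-1-yl]methoxy}-2-oxoacetate, via methyl oxalate 7 (not isolated)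
Conditions: ClC(O)CO2Me (1.05 equiv), Et3N, CH2Cl2, −78 °C; then CsOH (1.0 equiv), THF–H2O, 0 °C
Reagents that add atoms: methyl chlorooxoacetate, COC(=O)C(=O)Cl; caesium hydroxide, [Cs+].[OH-]
Why: Chemoselective O-acylation of the primary alcohol (the tertiary allylic alcohol is too hindered at −78 °C) followed by selective saponification of the unhindered methyl end of the mixed oxalate, with no stereocentre involved.

**Step 5**
Reactants: 9 methyl 2-(hydroxymethyl)prop-2-enoate
Product: 10 methyl 2-{[(tert-butyldimethylsilyl)oxy]methyl}prop-2-enoate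
Conditions: TBSCl, imidazole, CH2Cl2, rt
Reagents that add atoms: tert-butyldimethylsilyl chloride, CC(C)(C)[Si](C)(C)Cl
Why: Standard silyl ether protection of the primary allylic alcohol, needed so that only one hydroxyl is free in the union step.

**Step 6**
Reactants: 10 methyl 2-{[(tert-butyldimethylsilyl)oxy]methyl}prop-2-enoate
Product: 12 methyl (E)-3-bromo-2-{[(tert-butyldimethylsilyl)oxy]methyl}prop-2-enoate (Br trans to CO2Me), via dibromide 11 (not isolated)
Conditions: Br2, CH2Cl2, 0 °C → rt; then DBU, 0 °C
Reagents that add atoms: bromine, BrBr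
Why: Bromine addition followed by E2 dehydrobromination at the more acidic CH2Br hydrogens gives mainly the E-bromide, and the geometry is not critical because step 7 is stereoconvergent.

**Step 7 (key step)**
Reactants: 8 caesium oxalate; 12 methyl (E)-3-bromo-2-{[(tert-butyldimethylsilyl)oxy]methyl}prop-2-enoate (3 equiv)
Product: 13 methyl (E)-2-{[(tert-butyldimethylsilyl)oxy]methyl}-3-[(3aS,6R,7S,7aS)-3a-hydroxy-1-oxo-6-(propan-2-yl)octahydro-2-benzofuran-7-yl]prop-2-enoate (cis-fused hydroxy lactone; locants 1R,4S,5S,6S)
Conditions: Ir[dF(CF3)ppy]2(dtbbpy)PF6 (2 mol %), MeCN–DMF 4:1 (0.2 M), H2O (10 equiv), 450 nm LEDs, 40 °C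
Reagents that add atoms: none
Why: Proposed new method: one-electron oxidation of the oxalate and loss of one CO2 gives a primary alkoxycarbonyl radical (slow to lose the second CO2) that closes 5-exo-trig onto C5 on the face carrying its CH2O tether (cis-fused lactone, C5 set), and the secondary C6 radical, whose top face is blocked by the axial lactone CH2 and flanked by the iPr and acyl groups, adds from below to the bromine-bearing β-carbon of 12 and expels a bromine atom (reduced by the reduced photocatalyst or by more oxalate, so the process is redox-neutral) to give the more stable E-enoate; the closest known reaction types are oxalate-derived alkoxycarbonyl radical cyclisation–coupling cascades, Stork-type radical cyclisation–trapping and photoredox alkenylation by addition–fragmentation of vinyl sulfones.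

**Step 8**
Reactants: 13 hydroxy lactone
Product: 15 methyl (E)-2-{[(tert-butyldimethylsilyl)oxy]methyl}-3-[(6R,7S)-1-oxo-6-(propan-2-yl)-1,3,4,5,6,7-hexahydro-2-benzofuran-7-yl]prop-2-enoate, via tertiary mesylate 14 (not isolated)
Conditions: MsCl, Et3N, CH2Cl2, 0 °C; then DBU, 0 °C
Reagents that add atoms: methanesulfonyl chloride, CS(=O)(=O)Cl (its atoms end up in intermediate 14 only)
Why: Mesylation and E1cB elimination through the lactone enolate, in which loss of the acidic C5–H gives the conjugated tetrasubstituted butenolide while C1 and C6 are untouched.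

**Step 9**
Reactants: 15 butenolide methyl ester
Product: 17 (E)-2-{[(tert-butyldimethylsilyl)oxy]methyl}-3-[(6R,7S)-1-oxo-6-(propan-2-yl)-1,3,4,5,6,7-hexahydro-2-benzofuran-7-yl]prop-2-enoic acid, via ring-opened dilithium salt 16 (not isolated)
Conditions: LiOH, THF–H2O, rt; then 1 M HCl to pH 3
Reagents that add atoms: lithium hydroxide, [Li+].[OH-]
Why: Saponification cleaves the methyl ester and reversibly opens the butenolide, and the (Z)-γ-hydroxy acid relactonises on acidification, so only the side-chain acid is unmasked.

**Step 10**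
Reactants: 13 hydroxy lactone; 17 butenolide acid
Product: 21 bis-TBS ether of the target (free diacid; primary CH2O of fragment A acylated by fragment B), via dilithium salt 18 (not isolated), via trilithium alkoxide 19 (not isolated), via acyl imidazolide 20 (not isolated)
Conditions:
- Flask a: 13, LiOH·H2O (2.1 equiv), THF–H2O, 40 °C; evaporate and azeotrope with toluene.
- Flask b: 17, 1,1'-carbonyldiimidazole, THF, rt.
- Union: LiN(SiMe3)2 (1.0 equiv) is added to flask a in THF–DMF at −40 °C, the contents of flask b are added, and the mixture is warmed to 0 °C.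
- Work-up: 1 M HCl to pH 3.

Reagents that add atoms: lithium hydroxide, [Li+].[OH-]; lithium bis(trimethylsilyl)amide, [Li+].C[Si](C)(C)[N-][Si](C)(C)C (lithium of 19 only); 1,1'-carbonyldiimidazole, O=C(n1ccnc1)n1ccnc1 (imidazolyl group of 20 only)
Why: Saponification followed by Staab acyl-imidazolide esterification, in which the two carboxylates act as their own protection (a γ-hydroxy carboxylate cannot relactonise in base) and the single alkoxide, far more nucleophilic than a carboxylate and far less hindered at the primary than at the tertiary oxygen, takes the acyl group without touching any stereocentre.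

**Step 11**
Reactants: 21 bis-TBS ether of the target
Product: 22 target CNP0071646.2
Conditions: HF·pyridine, THF, 0 °C → rt
Reagents that add atoms: none
Why: Fluoride-mediated desilylation of the two primary allylic silyl ethers under mildly acidic conditions that spare the esters, the butenolide and the electron-poor tertiary carbinol.

## Compound list
1 | 3-methylbutanal | CC(C)CC=O | starting material
2 | but-3-en-2-one | CC(=O)C=C | starting material
3 | (2R)-5-oxo-2-(propan-2-yl)hexanal | CC(C)[C@H](C=O)CCC(C)=O | intermediate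
4 | (4R)-4-(propan-2-yl)cyclohex-2-en-1-one | CC(C)[C@H]1CCC(=O)C=C1 | intermediate
5 | (1S,4R)-1-{[dimethyl(propan-2-yloxy)silyl]methyl}-4-(propan-2-yl)cyclohex-2-en-1-ol | CC(C)[C@H]1CC[C@@](O)(C[Si](C)(C)OC(C)C)C=C1 | intermediate
6 | (1S,4R)-1-(hydroxymethyl)-4-(propan-2-yl)cyclohex-2-en-1-ol | CC(C)[C@H]1CC[C@@](O)(CO)C=C1 | intermediate
7 | [(1S,4R)-1-hydroxy-4-(propan-2-yl)cyclohex-2-en-1-yl]methyl methyl oxalate | CC(C)[C@H]1CC[C@@](O)(COC(=O)C(=O)OC)C=C1 | intermediate
8 | caesium 2-{[(1S,4R)-1-hydroxy-4-(propan-2-yl)cyclohex-2-en-1-yl]methoxy}-2-oxoacetate | CC(C)[C@H]1CC[C@@](O)(COC(=O)C(=O)[O-])C=C1.[Cs+] | intermediate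
9 | methyl 2-(hydroxymethyl)prop-2-enoate | C=C(CO)C(=O)OC | starting material
10 | methyl 2-{[(tert-butyldimethylsilyl)oxy]methyl}prop-2-enoate | C=C(CO[Si](C)(C)C(C)(C)C)C(=O)OC | intermediate
11 | methyl 2,3-dibromo-2-{[(tert-butyldimethylsilyl)oxy]methyl}propanoate (racemic) | COC(=O)C(Br)(CBr)CO[Si](C)(C)C(C)(C)C | intermediate
12 | methyl (E)-3-bromo-2-{[(tert-butyldimethylsilyl)oxy]methyl}prop-2-enoate | COC(=O)/C(=C/Br)CO[Si](C)(C)C(C)(C)C | intermediate
13 | hydroxy lactone, (3aS,6R,7S,7aS), E | CC(C)[C@H]1CC[C@@]2(O)COC(=O)[C@H]2[C@@H]1/C=C(\CO[Si](C)(C)C(C)(C)C)C(=O)OC | intermediate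
14 | tertiary mesylate of 13 | CC(C)[C@H]1CC[C@@]2(OS(C)(=O)=O)COC(=O)[C@H]2[C@@H]1/C=C(\CO[Si](C)(C)C(C)(C)C)C(=O)OC | intermediate
15 | butenolide methyl ester, (6R,7S), E | CC(C)[C@H]1CCC2=C(C(=O)OC2)[C@@H]1/C=C(\CO[Si](C)(C)C(C)(C)C)C(=O)OC | intermediate
16 | dilithium salt of the ring-opened hydroxy diacid from 15 | CC(C)[C@H]1CCC(CO)=C(C(=O)[O-])[C@@H]1/C=C(\CO[Si](C)(C)C(C)(C)C)C(=O)[O-].[Li+].[Li+] | intermediate
17 | butenolide acid, (6R,7S), E | CC(C)[C@H]1CCC2=C(C(=O)OC2)[C@@H]1/C=C(\CO[Si](C)(C)C(C)(C)C)C(=O)O | intermediate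
18 | dilithium (1S,2S,5R,6S)-6-[(E)-2-carboxylato-3-(TBSO)prop-1-enyl]-2-hydroxy-2-(hydroxymethyl)-5-(propan-2-yl)cyclohexane-1-carboxylate | CC(C)[C@H]1CC[C@@](O)(CO)[C@@H](C(=O)[O-])[C@@H]1/C=C(\CO[Si](C)(C)C(C)(C)C)C(=O)[O-].[Li+].[Li+] | intermediate
19 | trilithium primary alkoxide of 18 | CC(C)[C@H]1CC[C@@](O)(C[O-])[C@@H](C(=O)[O-])[C@@H]1/C=C(\CO[Si](C)(C)C(C)(C)C)C(=O)[O-].[Li+].[Li+].[Li+] | intermediate
20 | acyl imidazolide of 17 | CC(C)[C@H]1CCC2=C(C(=O)OC2)[C@@H]1/C=C(\CO[Si](C)(C)C(C)(C)C)C(=O)n3ccnc3 | intermediate
21 | bis-TBS ether of the target | CC(C)[C@H]1CC[C@@](O)(COC(=O)/C(=C/[C@H]2C3=C(CC[C@@H]2C(C)C)COC3=O)CO[Si](C)(C)C(C)(C)C)[C@@H](C(=O)O)[C@@H]1/C=C(\CO[Si](C)(C)C(C)(C)C)C(=O)O | intermediate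
22 | CNP0071646.2 | CC(C)[C@H]1CC[C@@](O)(COC(=O)/C(=C/[C@H]2C3=C(CC[C@@H]2C(C)C)COC3=O)CO)[C@@H](C(=O)O)[C@@H]1/C=C(\CO)C(=O)O | target

## Step count
- Total steps: 11.
- Longest linear sequence: 9 steps (1, 2, 3, 4, 7, 8, 9, 10, 11).

## Steps most likely to fail, with fallbacks

**Step 7 is the riskiest.** The alkoxycarbonyl radical may add to 12 before it cyclises. The hindered C6 radical may abstract hydrogen instead of adding to a β-substituted acrylate. Free bromine atoms may also attack allylic C–H bonds. The fallback sets out from 8 and 12 and returns at 13. It gives up the free-radical addition–fragmentation and lets nickel make the C6–C7 bond. NiCl2·glyme (10 mol %) and 4,4'-di-tert-butyl-2,2'-bipyridine are added to the same photocatalyst. Zerovalent nickel inserts into the C–Br bond of E-12, the alkenylnickel species captures the C6 radical on its open lower face, and reductive elimination delivers 13 with retention of the E geometry. No bromine atom is ever released, and no new compound is made (F0).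

**Step 10 is the second risk.** The trilithium salt may be poorly soluble. Any acylation at the C5 carboxylate would relactonise to the lactone and waste 20. The fallback sets out from 18 and returns at 21. It replaces self-protection by real protecting groups.
- Both carboxylates are alkylated with allyl bromide in DMF at 0 °C to give the diallyl ester diol F1.
- F1 is esterified at once at its primary hydroxyl with 17 under Yamaguchi conditions (2,4,6-trichlorobenzoyl chloride, Et3N, then DMAP, toluene, 0 °C) to give the coupled diallyl ester F2.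
- The allyl esters are removed with Pd(PPh3)4 and morpholine to give 21.

**Step 3 is the third risk.** The fairly bulky Grignard reagent may attack equatorially and give mainly the wrong C4 epimer. The fallback sets out from 4 and returns at 6. It builds C4 through an epoxide instead of a carbanion addition followed by oxidation. Dimethylsulfonium methylide (Me3SI, NaH, DMSO–THF, 0 °C) is small and adds irreversibly 1,2 along the axial trajectory, giving the vinyl spiro-epoxide (3S,6R)-6-(propan-2-yl)-1-oxaspiro[2.5]oct-4-ene F3. Hydroxide (KOH, DMSO–H2O, 60 °C) then opens F3 at its unhindered CH2 terminus to give 6.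

## Further compounds
F0 | step 7 | none | none
F1 | step 10 | diallyl ester diol: bis(prop-2-enyl) ester of the diacid of 18 | CC(C)[C@H]1CC[C@@](O)(CO)[C@@H](C(=O)OCC=C)[C@@H]1/C=C(\CO[Si](C)(C)C(C)(C)C)C(=O)OCC=C
F2 | step 10 | coupled diallyl ester: bis(prop-2-enyl) ester of 21 | CC(C)[C@H]1CC[C@@](O)(COC(=O)/C(=C/[C@H]2C3=C(CC[C@@H]2C(C)C)COC3=O)CO[Si](C)(C)C(C)(C)C)[C@@H](C(=O)OCC=C)[C@@H]1/C=C(\CO[Si](C)(C)C(C)(C)C)C(=O)OCC=C
F3 | step 3 | (3S,6R)-6-(propan-2-yl)-1-oxaspiro[2.5]oct-4-ene | CC(C)[C@H]1CC[C@@]2(CO2)C=C1
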